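| flask | substrate | first nucleophile | second nucleophile | remark | time |
|---|---|---|---|---|---|
| larch | 20 mM | 30 mM | 20 mM | the very flask that is asked about, followed so far |  |
| oak | 20 mM | 60 mM | 20 mM | run made earlier |  |
| flask | 20 mM | 30.0 mM | 20.0 mM |  | 40 min |

| run | time / min | other capture product / % | target / % |
|---|---|---|---|
| larch | 1.33 | 2.6 | 0.6 |
| larch | 2.50 | 6.2 | 2.6 |
| larch | 5.00 | 10.5 | 2.1 |
| larch | 8.00 | 16.2 | 4.4 |
| larch | 15.0 | 28.3 | 5.9 |
| oak | 4.00 | 7.1 | 4.0 |
| oak | 10.0 | 17.1 | 7.4 |
| oak | 20.0 | 29.5 | 10.9 |
| oak | 30.0 | 38.5 | 13.8 |
| oak | 40.0 | 45.0 | 14.3 |

(readings scatter by 0.5 percentage points)

1. ratio of other capture product to target at 50 s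
2. ratio of other capture product to target at 5.0 min
3. ratio of other capture product to target at 40 min
4. which of other capture product and target there is more of at 40 min

- on the list of suspects stand: substrate -> intermediate; first nucleophile + intermediate -> target; second nucleophile + intermediate -> other capture product; first nucleophile <-> dormant form; target <-> isomer of the product

In the oak run, with twice the first nucleophile of the larch flask, I read 17.1% of other capture product against 7.4% of target at 10.0 min. I multiplied that ratio by the charge of first nucleophile over the charge of second nucleophile and called the result the split, a selectivity factor: 6.93. The larch reading at 15.0 min gives 7.19, so doubling the charge about halved the ratio. I took this to mean that the dormant form, once in balance, holds a fixed share of first nucleophile; the charge drops out of the split, but that share stays inside it.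

I then ranked the events by speed. First comes capture of the intermediate: the two products summed follow one first-order feed, with 0.0281 min⁻¹ in oak and 0.0279 min⁻¹ in larch. Next I placed the balance of the dormant form, though the readings cannot time it, since the first larch target reading, 0.6%, stands close to the scatter of 0.5 percentage points. Then comes the feed, with a half-life of 24.7 min. Last comes a loss that shows late: by 40.0 min the feed reckons 67.5% for oak, but the products sum to 59.3%.

So for the larch flask I expected 4.62 once the balance stood, less before it, and more by 40 min, with other capture product ahead.

The forecast gave 4, 4.2 and 5.7, with other capture product ahead, and judged that “the dormant form matters little, if at all”.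

The larch flask gave 2.92, 3.66 and 6.27, with other capture product at 54.0% against 8.61% of target.

    substrate → intermediate (k = 0.0298 min⁻¹)
    first nucleophile + intermediate → target (k = 149 M⁻¹ min⁻¹)
    second nucleophile + intermediate → other capture product (k = 611 M⁻¹ min⁻¹)
    first nucleophile ⇌ dormant form (K = 0.870, k = 0.141 min⁻¹)
    target ⇌ isomer of the product (K = 16.2, k = 0.0286 min⁻¹)

At 50 s the forecast stood above the flask, and that time is shorter than the 4.9 min half-life of first nucleophile by its forward loss to dormant form, reckoned at 14.4 min. At 40 min, the split times second nucleophile left over first nucleophile in both forms gives 2.37, against 2.6 for the two capture rates. With 34 mM of substrate, the same reckoning gives 0.928 at that time, so capture there should run nearly even. That neighbour's computed ratio is 4.28, with 11.6% of target.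

(The earlier runs and the new flask stem from a simulated flask with made-up constants, noise included.)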